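**Plan**

- The retrosynthesis first cuts the ester C–O bond, giving 19-(furan-2-yl)nonadeca-5,7-diynoic acid and 11-(furan-2-yl)undeca-4,6-diyn-1-ol. Each diyne is then cut at its central sp–sp bond (C6–C7 of the acid, C5–C6 of the alcohol) into a furyl terminal alkyne and a 1-bromoalkyne.
- The furan of the acid half carries its chain at C2 only, with C3, C4 and C5 unsubstituted. Its C3=C4 bond is therefore cut back to the two vinyl groups of an allyl acrolein mixed acetal (C2, C3 and the ring oxygen from a vinyl carbinol, C4 and C5 from acrolein diethyl acetal).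
- Forward, acid half: silyl alkynol, aldehyde, vinyl carbinol, mixed acetal, ring-closing metathesis with aromatisation to the furan, desilylation, Cadiot–Chodkiewicz coupling with 6-bromohex-5-ynoic acid.
- Forward, alcohol half: the furan on the short C4 tether is taken from furan itself (C2 lithiation and alkylation, acetylide displacement, Cadiot–Chodkiewicz coupling with 5-bromopent-4-yn-1-ol). Esterification joins the halves last.
- The target has no stereocentre. The carbinol and acetal centres formed on the way are carried as mixtures and vanish on aromatisation.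

Key step: step 5

**Route**

Step 1
Reactants: 1 (triisopropylsilyl)acetylene; 2 12-bromododecan-1-ol
Product: 4 14-(triisopropylsilyl)tetradec-13-yn-1-ol, via lithium (triisopropylsilyl)acetylide 3 (not isolated)
Conditions: 1 (2.5 equiv), n-BuLi (2.4 equiv), THF, −78 → 0 °C; then 2, DMPU, 0 → 40 °C; H2O quench
Reagents that add atoms: none
Why: SN2 alkylation of a lithium acetylide by a primary bromide; the first equivalent of 3 only deprotonates the hydroxyl, and the resulting lithium alkoxide is a far poorer nucleophile than the acetylide in THF/DMPU, so the unprotected bromo alcohol should alkylate cleanly at carbon.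

Step 2
Reactants: 4 14-(triisopropylsilyl)tetradec-13-yn-1-ol
Product: 5 14-(triisopropylsilyl)tetradec-13-ynal
Conditions: TEMPO (10 mol%), PhI(OAc)2 (1.1 equiv), CH2Cl2, rt
Reagents that add atoms: none
Why: Oxoammonium-mediated (TEMPO/PhI(OAc)2) oxidation stops at the aldehyde for a primary alcohol and leaves the silyl alkyne untouched.

Step 3
Reactants: 5 14-(triisopropylsilyl)tetradec-13-ynal; 6 vinylmagnesium bromide
Product: 7 16-(triisopropylsilyl)hexadec-1-en-15-yn-3-ol (racemic)
Conditions: 6 (1.3 equiv), THF, −78 → 0 °C; aq NH4Cl
Reagents that add atoms: none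
Why: Grignard 1,2-addition to an unhindered aliphatic aldehyde; the carbinol centre forms racemic, which is immaterial because it becomes the sp2 C2 of the furan in step 5.

Step 4
Reactants: 7 16-(triisopropylsilyl)hexadec-1-en-15-yn-3-ol; 8 acrolein diethyl acetal
Product: 9 triisopropyl[14-(1-ethoxyprop-2-en-1-yloxy)hexadec-15-en-1-yn-1-yl]silane (mixture of diastereomers)
Conditions: 8 (5 equiv), PPTS (5 mol%), toluene, 40 °C, ca. 100 mbar (EtOH stripped); Et3N quench
Reagents that add atoms: none
Why: Acid-catalysed transacetalisation through the ethoxy-allyl oxocarbenium ion, driven by removal of ethanol and held at the mixed acetal by the excess of 8; the new acetal centre is uncontrolled, which does not matter because it is lost in step 5.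

Step 5
Reactants: 9 triisopropyl[14-(1-ethoxyprop-2-en-1-yloxy)hexadec-15-en-1-yn-1-yl]silane
Product: 11 triisopropyl[13-(furan-2-yl)tridec-1-yn-1-yl]silane, via ethoxydihydrofuran 10 (not isolated)
Conditions: RuCl2(H2IMes)(PCy3)(=CHPh) (second-generation Grubbs catalyst, 5 mol%), CH2Cl2 (0.01 M), 40 °C; then PPTS (20 mol%), 40 °C
Reagents that add atoms: none
Why: The ruthenium benzylidene exchanges onto one of the two monosubstituted vinyl groups of 9, and intramolecular [2+2] cycloaddition with the other followed by cycloreversion of the ruthenacyclobutane expels ethene and forms the future furan C3=C4 bond. The closest known reaction type is exactly this ring-closing metathesis of allyl acrolein mixed acetals to 2-alkoxy-2,5-dihydrofurans with acid-promoted aromatisation to furans. The single ring closes as a five-membered ring by carbon–carbon closure of a 1,6-diene across the acetal oxygen, the most favourable ring size for olefin metathesis. PPTS then ionises the ring acetal of 10 to a cyclic oxocarbenium ion, and loss of the proton at the former carbinol carbon gives the aromatic furan with release of ethanol. No stereocentre is created; the carbinol and acetal centres of 9 are both destroyed, so all diastereomers converge on 11. The step needs ring closure to outrun cross-metathesis and enyne metathesis, which high dilution, the fast five-ring closure of two terminal olefins and the bulky triisopropylsilyl cap on the alkyne secure, while the weak acid spares the acid-sensitive 2-alkylfuran.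

Step 6
Reactants: 11 triisopropyl[13-(furan-2-yl)tridec-1-yn-1-yl]silane
Product: 12 2-(tridec-12-yn-1-yl)furan
Conditions: TBAF (1.5 equiv), THF, 0 °C → rt
Reagents that add atoms: none
Why: Fluoride-induced protodesilylation of a silyl alkyne; the furan and the alkyl chain are inert to TBAF.

Step 7
Reactants: 13 hex-5-ynoic acid
Product: 14 6-bromohex-5-ynoic acid
Conditions: NBS (1.1 equiv), AgNO3 (10 mol%), acetone, rt, dark
Reagents that add atoms: N-bromosuccinimide, O=C1CCC(=O)N1Br
Why: Silver-catalysed bromination of a terminal alkyne through the silver acetylide is fast in acetone without base, so the free acid should neither lactonise nor need protection.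

Step 8
Reactants: 12 2-(tridec-12-yn-1-yl)furan; 14 6-bromohex-5-ynoic acid
Product: 15 19-(furan-2-yl)nonadeca-5,7-diynoic acid
Conditions: CuCl (10 mol%), NH2OH·HCl (0.3 equiv), n-BuNH2 (30% aq), THF/MeOH, 0 °C → rt, slow addition of 14; then citric acid to pH 4
Reagents that add atoms: none
Why: Cadiot–Chodkiewicz coupling of the copper acetylide of 12 (monovalent copper kept reduced by hydroxylamine) with the 1-bromoalkyne; the carboxylate is tolerated, and both homocoupled by-products differ sharply in polarity from the mono-acid and should be easy to remove.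

Step 9
Reactants: 16 furan; 17 1-bromo-4-chlorobutane
Product: 19 2-(4-chlorobutyl)furan, via 2-furyllithium 18 (not isolated)
Conditions: 16 (1.2 equiv), n-BuLi (1.0 equiv), THF, 0 °C; then 17, −78 °C → rt
Reagents that add atoms: none
Why: Furan is lithiated selectively at C2, and 2-furyllithium displaces bromide in preference to chloride, leaving the chloride as the handle for step 10.

Step 10
Reactants: 19 2-(4-chlorobutyl)furan; 20 lithium acetylide–ethylenediamine complex (LiC≡CH·H2NCH2CH2NH2)
Product: 21 2-(hex-5-yn-1-yl)furan
Conditions: 20 (1.5 equiv), NaI (10 mol%), DMSO, rt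
Reagents that add atoms: none
Why: SN2 displacement of a primary chloride by lithium acetylide in DMSO, assisted by in situ iodide exchange, is the standard route to terminal alkynes and does not affect the furan.

Step 11
Reactants: 22 pent-4-yn-1-ol
Product: 23 5-bromopent-4-yn-1-ol
Conditions: NBS (1.1 equiv), AgNO3 (10 mol%), acetone, rt, dark
Reagents that add atoms: N-bromosuccinimide, O=C1CCC(=O)N1Br
Why: Silver-catalysed alkyne C–H bromination as in step 7; the primary alcohol is not oxidised under these conditions.

Step 12
Reactants: 21 2-(hex-5-yn-1-yl)furan; 23 5-bromopent-4-yn-1-ol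
Product: 24 11-(furan-2-yl)undeca-4,6-diyn-1-ol
Conditions: CuCl (10 mol%), NH2OH·HCl (0.3 equiv), n-BuNH2 (30% aq), Et2O/MeOH, 0 °C → rt, slow addition of 23
Reagents that add atoms: none
Why: Cadiot–Chodkiewicz coupling of a terminal alkyne with a 1-bromoalkyne; the free hydroxyl is compatible, and the mono-alcohol should separate readily from the hydrocarbon and diol homodimers.

Step 13
Reactants: 15 19-(furan-2-yl)nonadeca-5,7-diynoic acid; 24 11-(furan-2-yl)undeca-4,6-diyn-1-ol
Product: 25 11-(furan-2-yl)undeca-4,6-diyn-1-yl 19-(furan-2-yl)nonadeca-5,7-diynoate (target)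
Conditions: N,N'-diisopropylcarbodiimide (1.2 equiv), DMAP (0.1 equiv), CH2Cl2, 0 °C → rt, dark
Reagents that add atoms: none
Why: Steglich esterification of an unhindered acid with a primary alcohol runs under near-neutral conditions that should leave both furans and both diynes intact.

**Compound list**

1 | (triisopropylsilyl)acetylene | C#C[Si](C(C)C)(C(C)C)C(C)C | starting material
2 | 12-bromododecan-1-ol | OCCCCCCCCCCCCBr | starting material
3 | lithium (triisopropylsilyl)acetylide | [Li+].[C-]#C[Si](C(C)C)(C(C)C)C(C)C | intermediate
4 | 14-(triisopropylsilyl)tetradec-13-yn-1-ol | OCCCCCCCCCCCCC#C[Si](C(C)C)(C(C)C)C(C)C | intermediate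
5 | 14-(triisopropylsilyl)tetradec-13-ynal | O=CCCCCCCCCCCCC#C[Si](C(C)C)(C(C)C)C(C)C | intermediate
6 | vinylmagnesium bromide | C=C[Mg]Br | starting material
7 | 16-(triisopropylsilyl)hexadec-1-en-15-yn-3-ol (racemic) | C=CC(O)CCCCCCCCCCCC#C[Si](C(C)C)(C(C)C)C(C)C | intermediate
8 | acrolein diethyl acetal (3,3-diethoxyprop-1-ene) | C=CC(OCC)OCC | starting material
9 | triisopropyl[14-(1-ethoxyprop-2-en-1-yloxy)hexadec-15-en-1-yn-1-yl]silane (mixture of diastereomers) | C=CC(OCC)OC(C=C)CCCCCCCCCCCC#C[Si](C(C)C)(C(C)C)C(C)C | intermediate
10 | triisopropyl[13-(5-ethoxy-2,5-dihydrofuran-2-yl)tridec-1-yn-1-yl]silane (cis/trans mixture) | CCOC1C=CC(CCCCCCCCCCCC#C[Si](C(C)C)(C(C)C)C(C)C)O1 | intermediate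
11 | triisopropyl[13-(furan-2-yl)tridec-1-yn-1-yl]silane | CC(C)[Si](C#CCCCCCCCCCCCc1ccco1)(C(C)C)C(C)C | intermediate
12 | 2-(tridec-12-yn-1-yl)furan | C#CCCCCCCCCCCCc1ccco1 | intermediate
13 | hex-5-ynoic acid | OC(=O)CCCC#C | starting material
14 | 6-bromohex-5-ynoic acid | OC(=O)CCCC#CBr | intermediate
15 | 19-(furan-2-yl)nonadeca-5,7-diynoic acid | OC(=O)CCCC#CC#CCCCCCCCCCCCc1ccco1 | intermediate
16 | furan | c1ccoc1 | starting material
17 | 1-bromo-4-chlorobutane | ClCCCCBr | starting material
18 | 2-furyllithium | [Li]c1ccco1 | intermediate
19 | 2-(4-chlorobutyl)furan | ClCCCCc1ccco1 | intermediate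
20 | lithium acetylide–ethylenediamine complex | [Li+].[C-]#C.NCCN | starting material
21 | 2-(hex-5-yn-1-yl)furan | C#CCCCCc1ccco1 | intermediate
22 | pent-4-yn-1-ol | OCCCC#C | starting material
23 | 5-bromopent-4-yn-1-ol | OCCCC#CBr | intermediate
24 | 11-(furan-2-yl)undeca-4,6-diyn-1-ol | OCCCC#CC#CCCCCc1ccco1 | intermediate
25 | 11-(furan-2-yl)undeca-4,6-diyn-1-yl 19-(furan-2-yl)nonadeca-5,7-diynoate | O=C(CCCC#CC#CCCCCCCCCCCCc1ccco1)OCCCC#CC#CCCCCc1ccco1 | target

**Step count**

Total: 13 steps. Longest linear sequence: 8 steps (steps 1, 2, 3, 4, 5, 6, 8, 13).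

**Steps most likely to fail**

1. Step 5. The ruthenium carbene may decay to hydride species that shift the allyl-acetal double bonds instead of closing the ring, or the dihydrofuran may degrade before the weak acid ionises its acetal. The fallback builds the furan by cyclodehydration instead and sets out from aldehyde 5. Addition of 2-(1,3-dioxolan-2-yl)ethylmagnesium bromide in THF at 0 °C should give the hydroxy acetal 1-(1,3-dioxolan-2-yl)-16-(triisopropylsilyl)hexadec-15-yn-3-ol F1. Dess–Martin oxidation should give the keto acetal 1-(1,3-dioxolan-2-yl)-16-(triisopropylsilyl)hexadec-15-yn-3-one F2. p-TsOH in wet acetone, then in warm toluene, should unmask the keto aldehyde 4-oxo-17-(triisopropylsilyl)heptadec-16-ynal F3, which closes in the Paal–Knorr manner with loss of water. The fallback comes back to the route at compound 11, replacing steps 3 to 5.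

2. Step 4. The acetal exchange is an equilibrium: it may stall, run on to the symmetrical bis-allyl acetal, or the acid may ionise the secondary allylic alcohol. The fallback makes the mixed acetal by metal catalysis instead and sets out from allylic alcohol 7. Addition of its hydroxyl to methoxyallene with Pd(OAc)2, 1,3-bis(diphenylphosphino)propane and Et3N in MeCN at rt should give the methoxy mixed acetal triisopropyl[14-(1-methoxyprop-2-en-1-yloxy)hexadec-15-en-1-yn-1-yl]silane F4. Under the conditions of step 5 this should close to triisopropyl[13-(5-methoxy-2,5-dihydrofuran-2-yl)tridec-1-yn-1-yl]silane F5 and aromatise with loss of methanol in place of ethanol. The fallback comes back to the route at compound 11.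

3. Step 8. The carboxylate of the bromoalkyne may partition into the aqueous amine, away from the lipophilic copper acetylide, so that reductive dimerisation of the bromoalkyne and oxidative dimerisation of the terminal alkyne outrun the cross-coupling. The fallback reverses the order of ester formation and coupling and sets out from bromo acid 14 and diynol 24. Esterification with N,N'-diisopropylcarbodiimide and DMAP in CH2Cl2 should give the neutral, lipophilic bromoalkyne ester 11-(furan-2-yl)undeca-4,6-diyn-1-yl 6-bromohex-5-ynoate F6. Cadiot–Chodkiewicz coupling of F6 with alkyne 12 (CuCl, NH2OH·HCl, a few equivalents of n-BuNH2, THF/MeOH, 0 °C) should then form the second diyne in a single organic phase. The fallback comes back to the route at compound 25, and step 13 is no longer needed.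

**Further compounds**

F1 | step 5 | 1-(1,3-dioxolan-2-yl)-16-(triisopropylsilyl)hexadec-15-yn-3-ol | OC(CCC1OCCO1)CCCCCCCCCCCC#C[Si](C(C)C)(C(C)C)C(C)C
F2 | step 5 | 1-(1,3-dioxolan-2-yl)-16-(triisopropylsilyl)hexadec-15-yn-3-one | O=C(CCC1OCCO1)CCCCCCCCCCCC#C[Si](C(C)C)(C(C)C)C(C)C
F3 | step 5 | 4-oxo-17-(triisopropylsilyl)heptadec-16-ynal | O=CCCC(=O)CCCCCCCCCCCC#C[Si](C(C)C)(C(C)C)C(C)C
F4 | step 4 | triisopropyl[14-(1-methoxyprop-2-en-1-yloxy)hexadec-15-en-1-yn-1-yl]silane | C=CC(OC)OC(C=C)CCCCCCCCCCCC#C[Si](C(C)C)(C(C)C)C(C)C
F5 | step 4 | triisopropyl[13-(5-methoxy-2,5-dihydrofuran-2-yl)tridec-1-yn-1-yl]silane | COC1C=CC(CCCCCCCCCCCC#C[Si](C(C)C)(C(C)C)C(C)C)O1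
F6 | step 8 | 11-(furan-2-yl)undeca-4,6-diyn-1-yl 6-bromohex-5-ynoate | O=C(CCCC#CBr)OCCCC#CC#CCCCCc1ccco1
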